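Take a millimolar of electrophile as our coin and ask what it costs in nucleophile.

    electrophile + nucleophile → acid set free + target (k1 = 140 M⁻¹ s⁻¹)
    nucleophile + acid set free ⇌ protonated nucleophile, settled at all times (K2 = 6.8 × 10⁵ M⁻¹)
    acid set free + free base ⇌ salt of the base (K3 = 13000 M⁻¹, k3 = 10000 M⁻¹ s⁻¹)
    electrophile + target → side product (k4 = 97 M⁻¹ s⁻¹)
    free base ⇌ dormant form (K5 = 4.2, k5 = 0.069 s⁻¹)

electrophile 0.20 mM; nucleophile 0.600 mM; free base 0.100 mM; time 40 s

- part of the electrophile that has reacted at 40 s
- share of the unused nucleophile that is free and not bound as protonated nucleophile, at 40 s

- in percentages every species weighs as the electrophile in it: one side product counts as two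
- run time (flask): 40 s

The bench rule says that the nucleophile, charged at more than the electrophile, stays constant (pseudo-first-order), which gives 96.5% reacted. But each turn of step 1 costs a second nucleophile, because at the start the equilibrium constant times the charge is 410 for the nucleophile against 1.3 for the free base.

So we define the demand as two nucleophile per electrophile charged, over the nucleophile charged: 0.667. That is no small number, so the bench rule fails here. Above 1 the nucleophile charged falls short of two for every electrophile charged, and that is the border of what follows.

Below the border, we replace the falling nucleophile by its mean, 0.400 mM, and take the target at 0.100 mM, half the electrophile charged. The electrophile then decays at 0.0657 s⁻¹, so 92.8% has reacted. Step 1 has run 0.158 mM, which makes the free share 64.2%. To test the mean, we hold the nucleophile at its reckoned end level instead, which gives 86.1%, lower by 6.6 percentage points, and we take that gap as the error of our figure.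

The forecast, on its own integration, says 91.2% and 63.7%, both lower than our two figures: “Each target made therefore consumes two nucleophile”.

The flask gives 91.3% and 63.7%. At 40.0 s this flask has 46.6% of its nucleophile left as free nucleophile, so 53.4% of the charge is gone; the demand times the electrophile passed through step 1, target plus half the side product, comes to 53.6% of the nucleophile charged. In a neighbouring flask with 0.80 mM of electrophile the demand is 2.67, past the border, and at two each the nucleophile charged matches 37.5% of that electrophile. That neighbouring flask reaches 65.3% reacted, with 2.59% of its nucleophile left, a free share of 5.34%, and 53.5% of its electrophile in side product.

The rate constants are those of an exercise; what happens was integrated by code.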